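All constants come from no measurement; the run is a simulation.

A small charge of E, 2.2 µM, has to work through 27 mM of solid X in this flask. X dissolves to L. E turns L into D and comes out unchanged, and L also decays by itself to G.

X 27 mM; E 2.2 µM; time 15 d

- the state of affairs at 15 d: stopped, and by what, or still going (for what has run out or reacted, a solid counts together with what of it has only dissolved) (all of X has reacted / it is still moving)
- part of the X that has turned into other species by 15 d (what has only dissolved does not count)
- how much D there is at 15 d, in percent of the X charged

- solid, in amounts per volume of the solution: X
- at the start none of X is in solution
- what has only dissolved of X counts as not reacted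
- the reaction counts as stopped when no species that holds the X changes by six tenths of a point or more over the second half of the time
- run time (flask): 15 d

    L + E → D + E, rate k1*[L]*[E]/(1 + ([L]/Km1) + ([D]/Kp1)) (Km1 = 16 mM, Kp1 = 16 mM, k1 = 1.8 × 10⁵ M⁻¹ h⁻¹)
    X ⇌ L, rate k2*(cs2 - [L]) while solid is left; crystals form when [L] > cs2 (cs2 = 15 mM, k2 = 0.057 h⁻¹)
    L → G (k3 = 0.019 h⁻¹)

My own reckoning starts with time. At its fastest, X dissolves in 1.32 d, and the run lasts 15 d, much longer. So I expect X to finish well inside the run, and the real question is the split between D and G.

Unbraked, E removes L 20.8 times as fast as the side step does. Call this ratio S, the selectivity factor. But L and D both slow E, by a factor of one plus (L + D) over 16 mM. L + D climbs from nothing towards the charge, so I take half the charge as its mean. That gives D a lead over G of 11.3 to one. The lead is S divided by the slowing factor at half the charge. It puts 91.9% of the charge into D.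

The forecast says all of X has reacted, with conversion 100% and D at 91.5%, holding that “inhibition narrows that lead only moderately”.

The simulation gives all of X has reacted, with conversion 100% and D at 91.5%.

In this flask, the D missing from the charge went to G: without the loss of L to G, D rises from 91.5% to 100%. This flask ends with 10.8 of D per G, against a lead of 11.3. Now take the neighbour flask, with 68 mM of X. My reckoning at half that charge gives a lead of 6.67, which puts 87.0% into D. The neighbour flask gives 87.1% as D and 12.9% as G.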